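**Retrosynthetic overview**
- The strategy rests on the C1–C2 bond of the indane five-membered ring, which joins the benzylic C1H2 (on C7a, next to C7–H) to the quaternary C2(CH3)2. Putting an NH back between these two carbons gives a 3,3-dimethyl-1,2,3,4-tetrahydroisoquinoline that already carries all three side chains.
- That amine comes from its Troc carbamate. The C5 acetoxymethyl group derives from a C5 styryl group (ozonolysis, reduction, acetylation) and the C7 butanoyloxymethyl group from a C7 methyl ester.
- The C6 2-chloroethyl and C5 styryl groups are installed together by one Pd/norbornene (Catellani) reaction on a 5-iodo-tetrahydroisoquinoline ester.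
- The azacycle is closed (C1–C8a) by an N-acyliminium Pictet–Spengler reaction of an α-tertiary Troc carbamate. The carbamate comes from a Curtius rearrangement of the acid obtained by alkylating tert-butyl isobutyrate enolate with the benzylic bromide of methyl 3-iodo-4-methylbenzoate.
- Ring order: the benzene ring is purchased, the six-membered azacycle is closed in step 5, and it is contracted to the cyclopentane in step 12.

Key step: step 12

Remark: the target has no stereocentre (C2 bears two methyl groups), so there is no enantiomer to select. The only stereo-element on the way is the E-alkene of the styryl intermediates, which is cleaved before the end.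

**Route**

Step 1
Reactants: 1 methyl 3-iodo-4-methylbenzoate
Product: 2 methyl 4-(bromomethyl)-3-iodobenzoate
Conditions: NBS (1.05 equiv), AIBN (cat.), PhCF3, 85 °C
Reagents that add atoms: N-bromosuccinimide, O=C1CCC(=O)N1Br
Why: Wohl–Ziegler radical bromination should be selective because the 4-methyl group holds the only benzylic C–H bonds, and near-stoichiometric NBS limits dibromide formation.

Step 2
Reactants: 2 methyl 4-(bromomethyl)-3-iodobenzoate; 3 tert-butyl 2-methylpropanoate (tert-butyl isobutyrate)
Product: 5 methyl 4-[3-(tert-butoxy)-2,2-dimethyl-3-oxopropyl]-3-iodobenzoate, via lithium ester enolate 4 (not isolated)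
Conditions: LDA (commercial solution, 1.1 equiv), THF, −78 °C; then 2, −78 → −20 °C
Reagents that add atoms: tert-butyl 2-methylpropanoate 3, CC(C)C(=O)OC(C)(C)C
Why: Ester enolate C-alkylation (SN2) of the benzylic bromide at low temperature should outrun Claisen attack on the aryl methyl ester; the tert-butyl ester is used because a second methyl ester could not later be cleaved selectively next to the benzoate.

Step 3
Reactants: 5 methyl 4-[3-(tert-butoxy)-2,2-dimethyl-3-oxopropyl]-3-iodobenzoate
Product: 6 3-[2-iodo-4-(methoxycarbonyl)phenyl]-2,2-dimethylpropanoic acid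
Conditions: TFA/CH2Cl2 (1:2), rt
Reagents that add atoms: none
Why: Acidolysis of the tert-butyl ester (loss of isobutene) should leave the methyl benzoate and the aryl iodide untouched.

Step 4
Reactants: 6 3-[2-iodo-4-(methoxycarbonyl)phenyl]-2,2-dimethylpropanoic acid; 7 2,2,2-trichloroethanol
Product: 10 methyl 3-iodo-4-[2-methyl-2-({[(2,2,2-trichloroethoxy)carbonyl]}amino)propyl]benzoate, via acyl azide 8 (not isolated), via isocyanate 9 (not isolated)
Conditions: DPPA, Et3N, toluene, rt → 90 °C; then Cl3CCH2OH (3 equiv), Bu2Sn(O2CC11H23)2 (5 mol%), 90 °C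
Reagents that add atoms: diphenylphosphoryl azide (DPPA), [N-]=[N+]=NP(=O)(Oc1ccccc1)Oc1ccccc1; 2,2,2-trichloroethanol 7, OCC(Cl)(Cl)Cl
Why: The Curtius rearrangement gives the α-tertiary isocyanate, and its tin-catalysed alcohol addition gives a Troc carbamate that is stable to strong acid, hydride and ozone yet removable by zinc in the presence of esters and an alkyl chloride.

Step 5
Reactants: 10 methyl 3-iodo-4-[2-methyl-2-({[(2,2,2-trichloroethoxy)carbonyl]}amino)propyl]benzoate; 11 paraformaldehyde (formaldehyde source)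
Product: 13 7-methyl 2-(2,2,2-trichloroethyl) 5-iodo-3,3-dimethyl-3,4-dihydro-1H-isoquinoline-2,7-dicarboxylate, via N-acyliminium ion 12 (not isolated)
Conditions: (CH2O)n (3 equiv), AcOH/H2SO4 (3:2), rt
Reagents that add atoms: paraformaldehyde 11, C=O
Why: This is an N-acyliminium Pictet–Spengler cyclisation in the sulfuric/acetic acid medium used for electron-poor phenethyl carbamates; only one position ortho to the side chain is free (the other bears iodine), the gem-dimethyl group favours closure, and the step is placed here because neither an alkene nor a benzylic ester would survive the acid.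

Step 6
Reactants: 13 7-methyl 2-(2,2,2-trichloroethyl) 5-iodo-3,3-dimethyl-3,4-dihydro-1H-isoquinoline-2,7-dicarboxylate; 14 1-bromo-2-chloroethane; 15 styrene
Product: 16 7-methyl 2-(2,2,2-trichloroethyl) 6-(2-chloroethyl)-3,3-dimethyl-5-[(E)-2-phenylethenyl]-3,4-dihydro-1H-isoquinoline-2,7-dicarboxylate
Conditions: Pd(OAc)2 (10 mol%), P(2-furyl)3 (22 mol%), norbornene (2 equiv), Cs2CO3 (3 equiv), 14 (5 equiv), 15 (1.5 equiv), MeCN, 90 °C
Reagents that add atoms: 1-bromo-2-chloroethane 14, ClCCBr; styrene 15, C=Cc1ccccc1
Why: In this Catellani ortho-alkylation with Heck termination, oxidative addition at C5–I and norbornene insertion are followed by palladation of the only free ortho C–H (C6), the palladacycle takes up the C–Br end of 14 while the C–Cl end stays, and norbornene extrusion plus Heck coupling with styrene gives the E-alkene; the C4 methylene is the ortho substituent that extrusion requires and the carbamate has no N–H.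

Step 7
Reactants: 16 7-methyl 2-(2,2,2-trichloroethyl) 6-(2-chloroethyl)-3,3-dimethyl-5-[(E)-2-phenylethenyl]-3,4-dihydro-1H-isoquinoline-2,7-dicarboxylate
Product: 17 2,2,2-trichloroethyl 6-(2-chloroethyl)-7-(hydroxymethyl)-3,3-dimethyl-5-[(E)-2-phenylethenyl]-3,4-dihydro-1H-isoquinoline-2-carboxylate
Conditions: DIBAL-H (2.5 equiv), CH2Cl2, −78 °C; Rochelle salt work-up
Reagents that add atoms: none
Why: DIBAL-H reduction of the aryl methyl ester at −78 °C should spare the hindered tertiary carbamate, the stilbene and the primary chloride, and the aluminium alkoxide is too weak a nucleophile to close an isochroman onto the chloroethyl group.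

Step 8
Reactants: 17 2,2,2-trichloroethyl 6-(2-chloroethyl)-7-(hydroxymethyl)-3,3-dimethyl-5-[(E)-2-phenylethenyl]-3,4-dihydro-1H-isoquinoline-2-carboxylate; 18 butanoic anhydride
Product: 19 2,2,2-trichloroethyl 7-[(butanoyloxy)methyl]-6-(2-chloroethyl)-3,3-dimethyl-5-[(E)-2-phenylethenyl]-3,4-dihydro-1H-isoquinoline-2-carboxylate
Conditions: (PrCO)2O, Et3N, DMAP (cat.), CH2Cl2, 0 °C → rt
Reagents that add atoms: butanoic anhydride 18, CCCC(=O)OC(=O)CCC
Why: DMAP-catalysed acylation of the only free hydroxyl group fixes the butanoate on the C7 carbinol before the second carbinol exists, so the two esters cannot be confused.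

Step 9
Reactants: 19 2,2,2-trichloroethyl 7-[(butanoyloxy)methyl]-6-(2-chloroethyl)-3,3-dimethyl-5-[(E)-2-phenylethenyl]-3,4-dihydro-1H-isoquinoline-2-carboxylate
Product: 21 2,2,2-trichloroethyl 7-[(butanoyloxy)methyl]-6-(2-chloroethyl)-5-(hydroxymethyl)-3,3-dimethyl-3,4-dihydro-1H-isoquinoline-2-carboxylate, via aryl aldehyde 20 (not isolated)
Conditions: O3, CH2Cl2/MeOH (4:1), −78 °C (Sudan III end point); then NaBH4, −78 → 0 °C
Reagents that add atoms: ozone, [O-][O+]=O
Why: Ozonolysis of the stilbene double bond should be far faster than attack on the arene, and borohydride work-up reduces the peroxidic intermediates and the aldehyde to the benzylic alcohol without touching the butanoate, the carbamate or the chloride.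

Step 10
Reactants: 21 2,2,2-trichloroethyl 7-[(butanoyloxy)methyl]-6-(2-chloroethyl)-5-(hydroxymethyl)-3,3-dimethyl-3,4-dihydro-1H-isoquinoline-2-carboxylate; 22 acetic anhydride
Product: 23 2,2,2-trichloroethyl 5-(acetoxymethyl)-7-[(butanoyloxy)methyl]-6-(2-chloroethyl)-3,3-dimethyl-3,4-dihydro-1H-isoquinoline-2-carboxylate
Conditions: Ac2O, pyridine, DMAP (cat.), CH2Cl2, rt
Reagents that add atoms: acetic anhydride 22, CC(=O)OC(C)=O
Why: Nucleophile-catalysed acetylation of the single free primary alcohol occurs under non-basic conditions, so no alkoxide forms that could displace the neighbouring chloride.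

Step 11
Reactants: 23 2,2,2-trichloroethyl 5-(acetoxymethyl)-7-[(butanoyloxy)methyl]-6-(2-chloroethyl)-3,3-dimethyl-3,4-dihydro-1H-isoquinoline-2-carboxylate
Product: 24 [5-(acetoxymethyl)-6-(2-chloroethyl)-3,3-dimethyl-1,2,3,4-tetrahydroisoquinolin-7-yl]methyl butanoate
Conditions: Zn dust, AcOH/THF, rt; NaHCO3 work-up
Reagents that add atoms: none
Why: Reductive fragmentation of the trichloroethyl carbamate (Troc removal: zinc insertion, β-elimination, decarboxylation) is orthogonal to both benzylic esters and to the unactivated primary chloride.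

Step 12
Reactants: 24 [5-(acetoxymethyl)-6-(2-chloroethyl)-3,3-dimethyl-1,2,3,4-tetrahydroisoquinolin-7-yl]methyl butanoate; 25 N-(benzyloxy)-N-(pivaloyloxy)-4-(trifluoromethyl)benzamide (anomeric amide)
Product: 28 [4-(acetoxymethyl)-5-(2-chloroethyl)-2,2-dimethyl-2,3-dihydro-1H-inden-6-yl]methyl butanoate, via N-benzyloxy hydrazide 26 (not isolated), via isodiazene 27 (not isolated)
Conditions: 25 (1.5 equiv), THF (0.2 M), 45 °C
Reagents that add atoms: none
Why: The secondary amine attacks the amide nitrogen of 25 with loss of pivalate (substitution at N) to give hydrazide 26, which expels benzyl 4-(trifluoromethyl)benzoate to form the 1,1-diazene 27; 27 loses N2 to a singlet 1,5-diradical (benzylic C1 and tertiary C3 of the former azacycle) that collapses by radical recombination. The closest known reaction type is the nitrogen deletion of cyclic benzylic secondary amines with anomeric amides, of which the tetrahydroisoquinoline-to-indane contraction is the parent case. The cyclopentane is closed by intramolecular radical–radical coupling within the former six-membered ring, so its size is fixed by the C1–C8a–C4a–C4–C3 tether. No stereocentre is formed because the new quaternary carbon carries two methyl groups. The step needs recombination to beat disproportionation (hydrogen transfer from a methyl group of the tertiary radical) and needs the hindered α-tertiary nitrogen to be aminated; the short tether and the singlet state of a diradical stabilised at both centres favour the former, and the unhindered benzylic flank of nitrogen together with excess 25 at high concentration supports the latter. The esters and the primary chloride are inert to 25.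

**Compound list**

1 | methyl 3-iodo-4-methylbenzoate | COC(=O)c1ccc(C)c(I)c1 | starting material
2 | methyl 4-(bromomethyl)-3-iodobenzoate | COC(=O)c1ccc(CBr)c(I)c1 | intermediate
3 | tert-butyl 2-methylpropanoate | CC(C)C(=O)OC(C)(C)C | starting material
4 | lithium enolate of tert-butyl 2-methylpropanoate | [Li+].CC(C)=C([O-])OC(C)(C)C | intermediate
5 | methyl 4-[3-(tert-butoxy)-2,2-dimethyl-3-oxopropyl]-3-iodobenzoate | COC(=O)c1ccc(CC(C)(C)C(=O)OC(C)(C)C)c(I)c1 | intermediate
6 | 3-[2-iodo-4-(methoxycarbonyl)phenyl]-2,2-dimethylpropanoic acid | COC(=O)c1ccc(CC(C)(C)C(=O)O)c(I)c1 | intermediate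
7 | 2,2,2-trichloroethanol | OCC(Cl)(Cl)Cl | starting material
8 | 3-[2-iodo-4-(methoxycarbonyl)phenyl]-2,2-dimethylpropanoyl azide | COC(=O)c1ccc(CC(C)(C)C(=O)N=[N+]=[N-])c(I)c1 | intermediate
9 | methyl 3-iodo-4-(2-isocyanato-2-methylpropyl)benzoate | COC(=O)c1ccc(CC(C)(C)N=C=O)c(I)c1 | intermediate
10 | methyl 3-iodo-4-[2-methyl-2-({[(2,2,2-trichloroethoxy)carbonyl]}amino)propyl]benzoate | COC(=O)c1ccc(CC(C)(C)NC(=O)OCC(Cl)(Cl)Cl)c(I)c1 | intermediate
11 | paraformaldehyde (as formaldehyde) | C=O | starting material
12 | N-methylidene-N-Troc iminium ion of 10 (N-acyliminium) | COC(=O)c1ccc(CC(C)(C)[N+](=C)C(=O)OCC(Cl)(Cl)Cl)c(I)c1 | intermediate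
13 | 7-methyl 2-(2,2,2-trichloroethyl) 5-iodo-3,3-dimethyl-3,4-dihydro-1H-isoquinoline-2,7-dicarboxylate | COC(=O)c1cc(I)c2CC(C)(C)N(C(=O)OCC(Cl)(Cl)Cl)Cc2c1 | intermediate
14 | 1-bromo-2-chloroethane | ClCCBr | starting material
15 | styrene | C=Cc1ccccc1 | starting material
16 | 7-methyl 2-(2,2,2-trichloroethyl) 6-(2-chloroethyl)-3,3-dimethyl-5-[(E)-2-phenylethenyl]-3,4-dihydro-1H-isoquinoline-2,7-dicarboxylate | COC(=O)c1cc2c(c(/C=C/c3ccccc3)c1CCCl)CC(C)(C)N(C(=O)OCC(Cl)(Cl)Cl)C2 | intermediate
17 | 2,2,2-trichloroethyl 6-(2-chloroethyl)-7-(hydroxymethyl)-3,3-dimethyl-5-[(E)-2-phenylethenyl]-3,4-dihydro-1H-isoquinoline-2-carboxylate | OCc1cc2c(c(/C=C/c3ccccc3)c1CCCl)CC(C)(C)N(C(=O)OCC(Cl)(Cl)Cl)C2 | intermediate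
18 | butanoic anhydride | CCCC(=O)OC(=O)CCC | starting material
19 | 2,2,2-trichloroethyl 7-[(butanoyloxy)methyl]-6-(2-chloroethyl)-3,3-dimethyl-5-[(E)-2-phenylethenyl]-3,4-dihydro-1H-isoquinoline-2-carboxylate | CCCC(=O)OCc1cc2c(c(/C=C/c3ccccc3)c1CCCl)CC(C)(C)N(C(=O)OCC(Cl)(Cl)Cl)C2 | intermediate
20 | 2,2,2-trichloroethyl 7-[(butanoyloxy)methyl]-6-(2-chloroethyl)-5-formyl-3,3-dimethyl-3,4-dihydro-1H-isoquinoline-2-carboxylate | CCCC(=O)OCc1cc2c(c(C=O)c1CCCl)CC(C)(C)N(C(=O)OCC(Cl)(Cl)Cl)C2 | intermediate
21 | 2,2,2-trichloroethyl 7-[(butanoyloxy)methyl]-6-(2-chloroethyl)-5-(hydroxymethyl)-3,3-dimethyl-3,4-dihydro-1H-isoquinoline-2-carboxylate | CCCC(=O)OCc1cc2c(c(CO)c1CCCl)CC(C)(C)N(C(=O)OCC(Cl)(Cl)Cl)C2 | intermediate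
22 | acetic anhydride | CC(=O)OC(C)=O | starting material
23 | 2,2,2-trichloroethyl 5-(acetoxymethyl)-7-[(butanoyloxy)methyl]-6-(2-chloroethyl)-3,3-dimethyl-3,4-dihydro-1H-isoquinoline-2-carboxylate | CCCC(=O)OCc1cc2c(c(COC(C)=O)c1CCCl)CC(C)(C)N(C(=O)OCC(Cl)(Cl)Cl)C2 | intermediate
24 | [5-(acetoxymethyl)-6-(2-chloroethyl)-3,3-dimethyl-1,2,3,4-tetrahydroisoquinolin-7-yl]methyl butanoate | CCCC(=O)OCc1cc2c(c(COC(C)=O)c1CCCl)CC(C)(C)NC2 | intermediate
25 | N-(benzyloxy)-N-(pivaloyloxy)-4-(trifluoromethyl)benzamide | CC(C)(C)C(=O)ON(OCc1ccccc1)C(=O)c1ccc(cc1)C(F)(F)F | starting material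
26 | N-(benzyloxy)-N-[tetrahydroisoquinolin-2-yl of 24]-4-(trifluoromethyl)benzamide (hydrazide adduct) | CCCC(=O)OCc1cc2c(c(COC(C)=O)c1CCCl)CC(C)(C)N(N(OCc3ccccc3)C(=O)c3ccc(cc3)C(F)(F)F)C2 | intermediate
27 | 1,1-diazene (isodiazene) of 24 | CCCC(=O)OCc1cc2c(c(COC(C)=O)c1CCCl)CC(C)(C)[N+](=[N-])C2 | intermediate
28 | [4-(acetoxymethyl)-5-(2-chloroethyl)-2,2-dimethyl-2,3-dihydro-1H-inden-6-yl]methyl butanoate | CCCC(=O)OCc1cc2c(c(COC(C)=O)c1CCCl)CC(C)(C)C2 | target

**Step count**

Total steps: 12. Longest linear sequence: 12 (from 1).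

**Steps most likely to fail**

Step 12 (nitrogen deletion). N-amination of the nitrogen next to the quaternary carbon may be slower than self-decomposition of the anomeric amide, and part of the diradical may disproportionate by hydrogen transfer from a methyl group instead of closing the ring. The fallback sets out from 24 and returns at 28 through the same isodiazene 27. The amine would be N-nitrosated with tert-butyl nitrite in CH2Cl2, an electrophile small enough for hindered secondary amines, to give the N-nitrosamine F1. Zinc dust in aqueous acetic acid at 0 °C should reduce it to the 1,1-disubstituted hydrazine (2-amino-tetrahydroisoquinoline) F2. Oxidation of F2 with PhI(OAc)2 (or yellow HgO) in CH2Cl2 at 0 °C to rt would generate 27, which loses N2 to give 28. This is the classical nitrosamine–hydrazine–oxidation entry to 1,1-diazenes and uses only ester-compatible reagents.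

Step 6 (Catellani reaction). Palladation of the C6–H bond, wedged between the palladium-bearing C5 and the C7 ester, may be slower than direct Heck coupling at C5 or than loss of 14 by base-induced elimination, so that the chloroethyl group is not installed. The fallback sets out from 13 and returns at 16, using the acidity that the ester confers on C6–H instead of Pd/norbornene. TMPMgCl·LiCl (THF, −30 °C) should magnesiate 13 between the ester and the iodine to give the arylmagnesium chloride F3, which is not isolated. CuI (10 mol%) and ethylene oxide would give the 2-arylethoxide, which closes onto the neighbouring methyl ester to form the δ-lactone F4. SOCl2 with catalytic ZnCl2 at 80 °C should open the lactone to the 2-chloroethyl acid chloride F5 (not isolated), and MeOH/pyridine would convert it into the chloro ester F6. A ligand-free Heck reaction of F6 with styrene 15 (Pd(OAc)2, Bu4NCl, K2CO3, DMF, 90 °C) would then give 16.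

Step 5 (Pictet–Spengler closure). Attack of the ring, deactivated by the ester and the iodine, on the N-acyliminium ion may be slow enough for acid cleavage of the N–C(tertiary) bond or formaldehyde-derived oligomers to compete. The fallback sets out from isocyanate 9 (made as in step 4, with the alcohol omitted) and returns at 13. In TfOH/CH2Cl2 (0 °C → rt) the protonated isocyanate, a stronger electrophile that needs no condensation step, should undergo Friedel–Crafts carbamoylation at the free ortho position to give the lactam F7. BH3·SMe2 in THF at reflux, followed by MeOH/HCl, should reduce the lactam but not the aryl ester, giving the secondary amine F8. TrocCl/pyridine in CH2Cl2 would then give 13.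

**Further compounds**

F1 | step 12 | [5-(acetoxymethyl)-6-(2-chloroethyl)-3,3-dimethyl-2-nitroso-1,2,3,4-tetrahydroisoquinolin-7-yl]methyl butanoate | CCCC(=O)OCc1cc2c(c(COC(C)=O)c1CCCl)CC(C)(C)N(N=O)C2
F2 | step 12 | [5-(acetoxymethyl)-2-amino-6-(2-chloroethyl)-3,3-dimethyl-1,2,3,4-tetrahydroisoquinolin-7-yl]methyl butanoate | CCCC(=O)OCc1cc2c(c(COC(C)=O)c1CCCl)CC(C)(C)N(N)C2
F3 | step 6 | C6-magnesiated 13 (arylmagnesium chloride, not isolated) | COC(=O)c1cc2c(c(I)c1[Mg]Cl)CC(C)(C)N(C(=O)OCC(Cl)(Cl)Cl)C2
F4 | step 6 | δ-lactone of the 5-iodo-N-Troc-tetrahydroisoquinoline (C7–C(=O)–O–CH2CH2–C6) | O=C1OCCc2c(I)c3CC(C)(C)N(C(=O)OCC(Cl)(Cl)Cl)Cc3cc12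
F5 | step 6 | 2,2,2-trichloroethyl 7-(chlorocarbonyl)-6-(2-chloroethyl)-5-iodo-3,3-dimethyl-3,4-dihydro-1H-isoquinoline-2-carboxylate (not isolated) | ClC(=O)c1cc2c(c(I)c1CCCl)CC(C)(C)N(C(=O)OCC(Cl)(Cl)Cl)C2
F6 | step 6 | 7-methyl 2-(2,2,2-trichloroethyl) 6-(2-chloroethyl)-5-iodo-3,3-dimethyl-3,4-dihydro-1H-isoquinoline-2,7-dicarboxylate | COC(=O)c1cc2c(c(I)c1CCCl)CC(C)(C)N(C(=O)OCC(Cl)(Cl)Cl)C2
F7 | step 5 | methyl 5-iodo-3,3-dimethyl-1-oxo-1,2,3,4-tetrahydroisoquinoline-7-carboxylate | COC(=O)c1cc(I)c2CC(C)(C)NC(=O)c2c1
F8 | step 5 | methyl 5-iodo-3,3-dimethyl-1,2,3,4-tetrahydroisoquinoline-7-carboxylate | COC(=O)c1cc(I)c2CC(C)(C)NCc2c1
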